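**Retrosynthetic overview**
- Last bond made: the exocyclic N–C bond to the imidazoledione. That ring is bought intact as 1-methylparabanic acid and condensed onto a 2-aminoimidazole.
- The 2-amino group comes from the imidazole C2–H by lithiation and azide transfer, then hydrogenation, which also frees the phenol.
- The imidazole is the only ring built: base-induced [3+2] cycloaddition of a benzyl-substituted TosMIC anion to an aldimine, then loss of sulfinate (van Leusen). N-methylation of the N-(2-cyanoethyl) cycloadduct and retro-Michael loss of acrylonitrile place the methyl next to the benzyl-bearing carbon.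
- The stereocentre is bought as (R)-4-methoxymandelic acid. Its carboxyl carbon becomes imidazole C4 and no bond to the carbinol carbon is broken.
- Ring order: both benzene rings bought, imidazole built, imidazoledione attached last.

Assumption: (R)-4-methoxymandelic acid (single enantiomer) and 1-methylparabanic acid are taken as catalogue compounds.

**Route**

Step 1
Reactants: 1 (R)-4-methoxymandelic acid
Product: 2 methyl (R)-4-methoxymandelate
Conditions: MeI, KHCO3, DMF, rt
Reagents that add atoms: iodomethane, CI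
Why: Carboxylate O-alkylation (SN2 esterification) under near-neutral conditions leaves the secondary benzylic alcohol and its configuration untouched.

Step 2
Reactants: 2 methyl (R)-4-methoxymandelate
Product: 3 methyl (2R)-2-(tert-butyldimethylsilyloxy)-2-(4-methoxyphenyl)acetate
Conditions: TBSCl, imidazole, DMF, rt
Reagents that add atoms: tert-butyldimethylsilyl chloride, CC(C)(C)[Si](C)(C)Cl
Why: Imidazole-promoted silyl ether formation at oxygen does not touch the C–O bond, so the (R) centre is retained.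

Step 3
Reactants: 3 methyl (2R)-2-(tert-butyldimethylsilyloxy)-2-(4-methoxyphenyl)acetate
Product: 4 (2R)-2-(tert-butyldimethylsilyloxy)-2-(4-methoxyphenyl)acetaldehyde
Conditions: i-Bu2AlH (1.1 equiv), CH2Cl2, −78 °C; aq. KNaC4H4O6 work-up; crude used at once
Reagents that add atoms: none
Why: Partial ester reduction stops at the aluminium hemiacetal at −78 °C, and the non-basic cold conditions do not enolise the α-silyloxy centre.

Step 4
Reactants: 5 p-toluenesulfonylmethyl isocyanide (TosMIC), 6 4-(benzyloxy)benzyl chloride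
Product: 7 1-(benzyloxy)-4-[2-isocyano-2-(p-toluenesulfonyl)ethyl]benzene (racemic)
Conditions: 30% aq. NaOH, CH2Cl2, n-Bu4NI (cat.), 0 °C
Reagents that add atoms: none
Why: Phase-transfer C-monoalkylation of the acidic TosMIC methylene with a reactive benzylic halide; the new centre is racemic and is lost on aromatisation in step 5.

Step 5
Reactants: 4 (2R)-2-(tert-butyldimethylsilyloxy)-2-(4-methoxyphenyl)acetaldehyde, 8 3-aminopropanenitrile, 7 1-(benzyloxy)-4-[2-isocyano-2-(p-toluenesulfonyl)ethyl]benzene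
Product: 11 1-(2-cyanoethyl)-4-[4-(benzyloxy)benzyl]-5-[(R)-(tert-butyldimethylsilyloxy)(4-methoxyphenyl)methyl]-1H-imidazole, via N-(2-cyanoethyl)aldimine 9 (not isolated), via 4-tosyl-2-imidazoline cycloadduct 10 (not isolated)
Conditions: 8, 4 Å MS, DMF, 0 °C; then 7, K2CO3, 0 °C → rt
Reagents that add atoms: none
Why: Van Leusen imidazole synthesis, a base-induced [3+2] cycloaddition of the TosMIC anion across the C=N bond followed by sulfinate elimination; the carbinol centre is a spectator that is retained under the mild carbonate base.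

Step 6
Reactants: 11 1-(2-cyanoethyl)-4-[4-(benzyloxy)benzyl]-5-[(R)-(tert-butyldimethylsilyloxy)(4-methoxyphenyl)methyl]-1H-imidazole
Product: 13 5-[4-(benzyloxy)benzyl]-4-[(R)-(tert-butyldimethylsilyloxy)(4-methoxyphenyl)methyl]-1-methyl-1H-imidazole, via 1-(2-cyanoethyl)-3-methylimidazolium iodide 12 (not isolated)
Conditions: MeI, MeCN, 40 °C; evaporate; then 1 M aq. NaOH, THF, 0 °C → rt
Reagents that add atoms: iodomethane, CI
Why: Quaternisation at the only pyridine-type nitrogen, then retro-Michael (E1cB) loss of acrylonitrile from the imidazolium, puts the methyl on the nitrogen next to the benzyl-bearing carbon with full regiocontrol.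

Step 7
Reactants: 13 5-[4-(benzyloxy)benzyl]-4-[(R)-(tert-butyldimethylsilyloxy)(4-methoxyphenyl)methyl]-1-methyl-1H-imidazole
Product: 15 2-azido-5-[4-(benzyloxy)benzyl]-4-[(R)-(tert-butyldimethylsilyloxy)(4-methoxyphenyl)methyl]-1-methyl-1H-imidazole, via 2-lithioimidazole 14 (not isolated)
Conditions: n-BuLi, THF, −78 °C; then TsN3, −78 °C; sat. aq. NH4Cl
Reagents that add atoms: p-toluenesulfonyl azide, Cc1ccc(cc1)S(=O)(=O)N=[N+]=[N-]
Why: Kinetic deprotonation at C2, the most acidic C–H of an N-methylimidazole, then electrophilic azide transfer from the sulfonyl azide; the benzylic carbinol C–H is not attacked at −78 °C.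

Step 8
Reactants: 15 2-azido-5-[4-(benzyloxy)benzyl]-4-[(R)-(tert-butyldimethylsilyloxy)(4-methoxyphenyl)methyl]-1-methyl-1H-imidazole
Product: 16 4-({2-amino-4-[(R)-(tert-butyldimethylsilyloxy)(4-methoxyphenyl)methyl]-1-methyl-1H-imidazol-5-yl}methyl)phenol
Conditions: H2 (1 atm), 10% Pd/C, EtOAc/EtOH, rt; monitored and stopped at full debenzylation
Reagents that add atoms: none
Why: Catalytic hydrogenation reduces the azide and hydrogenolyses the aryl benzyl ether, while the hindered benzylic silyl ether is a poor hydrogenolysis substrate in the basic medium set by the aminoimidazole.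

Step 9
Reactants: 16 4-({2-amino-4-[(R)-(tert-butyldimethylsilyloxy)(4-methoxyphenyl)methyl]-1-methyl-1H-imidazol-5-yl}methyl)phenol, 17 1-methylparabanic acid
Product: 19 4-({4-[(R)-(tert-butyldimethylsilyloxy)(4-methoxyphenyl)methyl]-5-(4-hydroxybenzyl)-1-methyl-1H-imidazol-2-yl}amino)-1-methyl-1H-imidazole-2,5-dione, via 1-methyl-4-(trimethylsilyloxy)imidazole-2,5-dione 18 (not isolated)
Conditions: 17, BSA, MeCN, reflux; evaporate; then 16, PhMe, reflux; MeOH quench
Reagents that add atoms: none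
Why: Addition–elimination of the 2-amino group at the O-silyl imidate carbon (C4, next to the former N–H) of the activated trione with loss of silanol, the condensation used for naamidine-type dehydrohydantoins, proceeds under neutral conditions that leave the carbinol centre alone.

Step 10
Reactants: 19 4-({4-[(R)-(tert-butyldimethylsilyloxy)(4-methoxyphenyl)methyl]-5-(4-hydroxybenzyl)-1-methyl-1H-imidazol-2-yl}amino)-1-methyl-1H-imidazole-2,5-dione
Product: 20 4-({4-[(R)-hydroxy(4-methoxyphenyl)methyl]-5-(4-hydroxybenzyl)-1-methyl-1H-imidazol-2-yl}amino)-1-methyl-1H-imidazole-2,5-dione (CNP0181743.1)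
Conditions: n-Bu4NF, AcOH (1:1), THF, 0 °C → rt
Reagents that add atoms: none
Why: Fluoride-driven Si–O cleavage, buffered with acetic acid to spare the acyl-amidine ring and avoid acid ionisation of the p-methoxybenzylic carbinol, releases the (R)-alcohol with retention.

**Compound list**

1 | (R)-4-methoxymandelic acid, (2R)-2-hydroxy-2-(4-methoxyphenyl)acetic acid | COc1ccc([C@@H](O)C(=O)O)cc1 | starting material
2 | methyl (2R)-2-hydroxy-2-(4-methoxyphenyl)acetate | COc1ccc([C@@H](O)C(=O)OC)cc1 | intermediate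
3 | methyl (2R)-2-[(tert-butyldimethylsilyl)oxy]-2-(4-methoxyphenyl)acetate | COc1ccc([C@@H](O[Si](C)(C)C(C)(C)C)C(=O)OC)cc1 | intermediate
4 | (2R)-2-[(tert-butyldimethylsilyl)oxy]-2-(4-methoxyphenyl)acetaldehyde | COc1ccc([C@@H](O[Si](C)(C)C(C)(C)C)C=O)cc1 | intermediate
5 | p-toluenesulfonylmethyl isocyanide (TosMIC) | Cc1ccc(cc1)S(=O)(=O)C[N+]#[C-] | starting material
6 | 4-(benzyloxy)benzyl chloride, 1-(benzyloxy)-4-(chloromethyl)benzene | ClCc1ccc(OCc2ccccc2)cc1 | starting material
7 | 1-(benzyloxy)-4-[2-isocyano-2-(4-methylbenzenesulfonyl)ethyl]benzene (racemic) | Cc1ccc(cc1)S(=O)(=O)C(Cc1ccc(OCc2ccccc2)cc1)[N+]#[C-] | intermediate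
8 | 3-aminopropanenitrile | NCCC#N | starting material
9 | 3-{[(1E,2R)-2-[(tert-butyldimethylsilyl)oxy]-2-(4-methoxyphenyl)ethylidene]amino}propanenitrile | COc1ccc([C@@H](O[Si](C)(C)C(C)(C)C)/C=N/CCC#N)cc1 | intermediate (not isolated)
10 | 3-[4-{[4-(benzyloxy)phenyl]methyl}-5-{(R)-[(tert-butyldimethylsilyl)oxy](4-methoxyphenyl)methyl}-4-(4-methylbenzenesulfonyl)-4,5-dihydro-1H-imidazol-1-yl]propanenitrile (ring diastereomers, side-chain centre R) | COc1ccc([C@@H](O[Si](C)(C)C(C)(C)C)C2N(CCC#N)C=NC2(Cc2ccc(OCc3ccccc3)cc2)S(=O)(=O)c2ccc(C)cc2)cc1 | intermediate (not isolated)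
11 | 3-[4-{[4-(benzyloxy)phenyl]methyl}-5-{(R)-[(tert-butyldimethylsilyl)oxy](4-methoxyphenyl)methyl}-1H-imidazol-1-yl]propanenitrile | COc1ccc([C@@H](O[Si](C)(C)C(C)(C)C)c2n(CCC#N)cnc2Cc2ccc(OCc3ccccc3)cc2)cc1 | intermediate
12 | 4-{[4-(benzyloxy)phenyl]methyl}-5-{(R)-[(tert-butyldimethylsilyl)oxy](4-methoxyphenyl)methyl}-1-(2-cyanoethyl)-3-methylimidazolium iodide | COc1ccc([C@@H](O[Si](C)(C)C(C)(C)C)c2n(CCC#N)c[n+](C)c2Cc2ccc(OCc3ccccc3)cc2)cc1.[I-] | intermediate (not isolated)
13 | 5-{[4-(benzyloxy)phenyl]methyl}-4-{(R)-[(tert-butyldimethylsilyl)oxy](4-methoxyphenyl)methyl}-1-methyl-1H-imidazole | COc1ccc([C@@H](O[Si](C)(C)C(C)(C)C)c2ncn(C)c2Cc2ccc(OCc3ccccc3)cc2)cc1 | intermediate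
14 | 2-lithio derivative of 13 | COc1ccc([C@@H](O[Si](C)(C)C(C)(C)C)c2nc([Li])n(C)c2Cc2ccc(OCc3ccccc3)cc2)cc1 | intermediate (not isolated)
15 | 2-azido-5-{[4-(benzyloxy)phenyl]methyl}-4-{(R)-[(tert-butyldimethylsilyl)oxy](4-methoxyphenyl)methyl}-1-methyl-1H-imidazole | COc1ccc([C@@H](O[Si](C)(C)C(C)(C)C)c2nc(N=[N+]=[N-])n(C)c2Cc2ccc(OCc3ccccc3)cc2)cc1 | intermediate
16 | 4-{[2-amino-4-{(R)-[(tert-butyldimethylsilyl)oxy](4-methoxyphenyl)methyl}-1-methyl-1H-imidazol-5-yl]methyl}phenol | COc1ccc([C@@H](O[Si](C)(C)C(C)(C)C)c2nc(N)n(C)c2Cc2ccc(O)cc2)cc1 | intermediate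
17 | 1-methylparabanic acid, 1-methylimidazolidine-2,4,5-trione | CN1C(=O)NC(=O)C1=O | starting material
18 | 1-methyl-4-[(trimethylsilyl)oxy]-1H-imidazole-2,5-dione | CN1C(=O)N=C(O[Si](C)(C)C)C1=O | intermediate (not isolated)
19 | 4-[(4-{(R)-[(tert-butyldimethylsilyl)oxy](4-methoxyphenyl)methyl}-5-[(4-hydroxyphenyl)methyl]-1-methyl-1H-imidazol-2-yl)amino]-1-methyl-1H-imidazole-2,5-dione | COc1ccc([C@@H](O[Si](C)(C)C(C)(C)C)c2nc(NC3=NC(=O)N(C)C3=O)n(C)c2Cc2ccc(O)cc2)cc1 | intermediate
20 | 4-[(4-[(R)-hydroxy(4-methoxyphenyl)methyl]-5-[(4-hydroxyphenyl)methyl]-1-methyl-1H-imidazol-2-yl)amino]-1-methyl-1H-imidazole-2,5-dione (CNP0181743.1) | COc1ccc([C@@H](O)c2nc(NC3=NC(=O)N(C)C3=O)n(C)c2Cc2ccc(O)cc2)cc1 | target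

**Step count**

Total steps: 10. Longest linear sequence: 9 steps (1 → 20 through steps 1–3 and 5–10); step 4 is a one-step side branch.

**Three steps most likely to fail**

Step 5. The C–C bond forms between a tertiary TosMIC carbanion and a branched aldimine whose α-hydrogen is benzylic, so a low yield or partial loss of optical purity is possible; the enantiomeric purity of 11 should be checked by chiral HPLC. The fallback sets out from 9 and comes back at 13. Parent TosMIC 5, which is more acidic and unhindered, is used in the cycloaddition (K2CO3, DMF, 0 °C) to give, through the 4-tosyl-2-imidazoline F1, the 1-(2-cyanoethyl)-5-substituted imidazole F2. MeI then aq. NaOH, as in step 6, converts it through the imidazolium iodide F3 into the 1-methyl-4-substituted imidazole F4. NIS (MeCN, 0 °C) iodinates the free and most nucleophilic C5 to give the 5-iodoimidazole F5. Negishi coupling of F5 with 4-(benzyloxy)benzylzinc chloride F6 (from 6, Zn dust, LiCl, THF) under Pd(PPh3)4 (THF, 50 °C) gives 13.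

Step 7. n-BuLi could also deprotonate the doubly benzylic silyloxy C–H (racemisation, silyl migration) or the benzyl ether CH2, and 2-azidoimidazoles are labile. The fallback sets out from 13 and comes back at 15, with no carbanion involved. NBS (1.0 equiv, MeCN, 0 °C) brominates the only free ring position to give the 2-bromoimidazole F7. Copper-catalysed azidation (CuI, NaN3, N,N'-dimethylethylenediamine, sodium ascorbate NaC6H7O6, EtOH/H2O, 60 °C) then gives 15.

Step 8. The C–O bond at the carbinol carbon is doubly benzylic and sits on an electron-rich 2-aminoimidazole, so over-hydrogenolysis to the deoxy compound is the main danger. The fallback sets out from 13 and comes back at 16; it moves the debenzylation ahead of the amination and reduces the azide without hydrogen. The benzyl ether is hydrogenolysed at 13 (H2, 10% Pd/C, EtOAc), where the ring is not yet amino-activated and no azide is present, to give the phenol F8. TBSCl/imidazole gives the bis-silyl ether F9. n-BuLi gives the 2-lithio species F10 and TsN3 the azide F11. Propane-1,3-dithiol/Et3N (MeOH, rt) reduces the azide to the amine F12. K2CO3/MeOH (rt) cleaves only the aryl silyl ether and delivers 16.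

**Further compounds**

F1 | step 5 | 3-[5-{(R)-[(tert-butyldimethylsilyl)oxy](4-methoxyphenyl)methyl}-4-(4-methylbenzenesulfonyl)-4,5-dihydro-1H-imidazol-1-yl]propanenitrile | COc1ccc([C@@H](O[Si](C)(C)C(C)(C)C)C2N(CCC#N)C=NC2S(=O)(=O)c2ccc(C)cc2)cc1
F2 | step 5 | 3-[5-{(R)-[(tert-butyldimethylsilyl)oxy](4-methoxyphenyl)methyl}-1H-imidazol-1-yl]propanenitrile | COc1ccc([C@@H](O[Si](C)(C)C(C)(C)C)c2cncn2CCC#N)cc1
F3 | step 5 | 5-{(R)-[(tert-butyldimethylsilyl)oxy](4-methoxyphenyl)methyl}-1-(2-cyanoethyl)-3-methylimidazolium iodide | COc1ccc([C@@H](O[Si](C)(C)C(C)(C)C)c2c[n+](C)cn2CCC#N)cc1.[I-]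
F4 | step 5 | 4-{(R)-[(tert-butyldimethylsilyl)oxy](4-methoxyphenyl)methyl}-1-methyl-1H-imidazole | COc1ccc([C@@H](O[Si](C)(C)C(C)(C)C)c2cn(C)cn2)cc1
F5 | step 5 | 4-{(R)-[(tert-butyldimethylsilyl)oxy](4-methoxyphenyl)methyl}-5-iodo-1-methyl-1H-imidazole | COc1ccc([C@@H](O[Si](C)(C)C(C)(C)C)c2ncn(C)c2I)cc1
F6 | step 5 | 4-(benzyloxy)benzylzinc chloride | Cl[Zn]Cc1ccc(OCc2ccccc2)cc1
F7 | step 7 | 5-{[4-(benzyloxy)phenyl]methyl}-2-bromo-4-{(R)-[(tert-butyldimethylsilyl)oxy](4-methoxyphenyl)methyl}-1-methyl-1H-imidazole | COc1ccc([C@@H](O[Si](C)(C)C(C)(C)C)c2nc(Br)n(C)c2Cc2ccc(OCc3ccccc3)cc2)cc1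
F8 | step 8 | 4-{[4-{(R)-[(tert-butyldimethylsilyl)oxy](4-methoxyphenyl)methyl}-1-methyl-1H-imidazol-5-yl]methyl}phenol | COc1ccc([C@@H](O[Si](C)(C)C(C)(C)C)c2ncn(C)c2Cc2ccc(O)cc2)cc1
F9 | step 8 | 4-{(R)-[(tert-butyldimethylsilyl)oxy](4-methoxyphenyl)methyl}-5-({4-[(tert-butyldimethylsilyl)oxy]phenyl}methyl)-1-methyl-1H-imidazole | COc1ccc([C@@H](O[Si](C)(C)C(C)(C)C)c2ncn(C)c2Cc2ccc(O[Si](C)(C)C(C)(C)C)cc2)cc1
F10 | step 8 | 2-lithio derivative of F9 | COc1ccc([C@@H](O[Si](C)(C)C(C)(C)C)c2nc([Li])n(C)c2Cc2ccc(O[Si](C)(C)C(C)(C)C)cc2)cc1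
F11 | step 8 | 2-azido-4-{(R)-[(tert-butyldimethylsilyl)oxy](4-methoxyphenyl)methyl}-5-({4-[(tert-butyldimethylsilyl)oxy]phenyl}methyl)-1-methyl-1H-imidazole | COc1ccc([C@@H](O[Si](C)(C)C(C)(C)C)c2nc(N=[N+]=[N-])n(C)c2Cc2ccc(O[Si](C)(C)C(C)(C)C)cc2)cc1
F12 | step 8 | 4-{(R)-[(tert-butyldimethylsilyl)oxy](4-methoxyphenyl)methyl}-5-({4-[(tert-butyldimethylsilyl)oxy]phenyl}methyl)-1-methyl-1H-imidazol-2-amine | COc1ccc([C@@H](O[Si](C)(C)C(C)(C)C)c2nc(N)n(C)c2Cc2ccc(O[Si](C)(C)C(C)(C)C)cc2)cc1
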